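The synthesis rests on disconnecting C11–C12 (daucane numbering), the bond between the methyl-bearing side-chain carbon on C4 of cyclopentane ring A and the ester O–CH2. Both carbons are natural acceptors: C11 is carried as the carbonyl of a 4-acetyl group, which a reductive aldol closure of ring A installs, and C12 is formaldehyde-like. Polarity reversal of C12 as a (vanilloyloxy)methyl stannane allows a Stille union with the enol triflate of the tricyclic methyl ketone, which attaches the whole unprotected ester in one operation. The triflate already contains the 5,8-oxygen bridge, made by peracid epoxidation and transannular etherification; hydrogenation of the C11=C13 methylene finishes the target.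

Key step: step 10

Remarks: Daucane numbering is used for all bicyclic and tricyclic compounds: C1 is the quaternary ring-fusion carbon with methyl C15; C2, C3 and C4 complete cyclopentane ring A; C5 is the oxygen-bearing ring-fusion carbon; C6 to C10 complete the seven-membered ring, with methyl C14 on C8; the side chain on C4 is C11, C12 (OCH2) and C13. β is the face of C15. Compounds 1, 2 and 16 are assumed to be purchased.

Step 1
Reactants: 1 4-methylpent-4-enoic acid; 2 prop-2-en-1-yl propanoate
Product: 4 prop-2-en-1-yl 2,6-dimethyl-3-oxohept-6-enoate (racemic), via 1-(4-methylpent-4-enoyl)imidazole 3 (not isolated)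
Conditions: 1, CDI, THF, rt; added to 2 (2.1 equiv) + LiN(iPr)2 (2.1 equiv), THF, −78 → −20 °C; 1 M HCl
Reagents that add atoms: none
Why: Crossed Claisen condensation, in which the lithium enolate of 2 is C-acylated by acyl imidazole 3 and the second equivalent of enolate deprotonates the β-keto ester, so the reaction should stop at 4.

Step 2
Reactants: 4 prop-2-en-1-yl 2,6-dimethyl-3-oxohept-6-enoate; 5 3-bromoprop-1-ene
Product: 6 prop-2-en-1-yl 2,6-dimethyl-3-oxo-2-(prop-2-en-1-yl)hept-6-enoate (racemic)
Conditions: K2CO3, acetone, reflux
Reagents that add atoms: none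
Why: C-Alkylation of the stabilized β-keto ester enolate with the allylic bromide builds the quaternary carbon as a racemate, which is acceptable because step 4 is enantioconvergent.

Step 3
Reactants: 6 prop-2-en-1-yl 2,6-dimethyl-3-oxo-2-(prop-2-en-1-yl)hept-6-enoate
Product: 7 prop-2-en-1-yl 1,4-dimethyl-7-oxocyclohept-3-ene-1-carboxylate (racemic)
Conditions: RuCl2(=CHPh)(PCy3)(H2IMes) (second-generation Grubbs catalyst, 5 mol%), CH2Cl2 (0.005 M), 40 °C
Reagents that add atoms: none
Why: Ring-closing olefin metathesis between the C-allyl group and the 1,1-disubstituted terminus closes the seven-membered ring with the trisubstituted C8=C9 alkene, while closure onto the ester allyl group would need the disfavoured s-trans ester rotamer and high dilution suppresses cross-metathesis.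

Step 4
Reactants: 7 prop-2-en-1-yl 1,4-dimethyl-7-oxocyclohept-3-ene-1-carboxylate
Product: 8 (2R)-2,5-dimethyl-2-(prop-2-en-1-yl)cyclohept-4-en-1-one
Conditions: Pd2(dba)3 (2.5 mol%), (S)-t-Bu-PHOX (6 mol%), toluene, 30 °C
Reagents that add atoms: none
Why: Decarboxylative asymmetric allylic alkylation (Tsuji–Trost type) passes both enantiomers of 7 through one prochiral enolate and a π-allyl palladium cation, and the chiral phosphinooxazoline ligand decides the enolate face, the (S)-ligand being chosen by analogy with 2-methylcycloalkanone substrates to set C1 as R.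

Step 5
Reactants: 8 (2R)-2,5-dimethyl-2-(prop-2-en-1-yl)cyclohept-4-en-1-one; 9 but-3-en-2-one
Product: 10 (2R)-2,5-dimethyl-2-[(2E)-4-oxopent-2-en-1-yl]cyclohept-4-en-1-one
Conditions: 9 (5 equiv), RuCl2(=CH-C6H4-2-OiPr)(H2IMes) (second-generation Hoveyda–Grubbs catalyst, 5 mol%), CH2Cl2, 40 °C
Reagents that add atoms: none
Why: Olefin cross-metathesis of the terminal allyl group with the electron-poor enone should give the E-enone, and the trisubstituted ring alkene does not take part.

Step 6
Reactants: 10 (2R)-2,5-dimethyl-2-[(2E)-4-oxopent-2-en-1-yl]cyclohept-4-en-1-one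
Product: 11 1-[(3S,3aS,8aR)-3a-hydroxy-6,8a-dimethyl-1,2,3,3a,4,5,8,8a-octahydroazulen-3-yl]ethan-1-one (4β-acetyl, 5β-OH, both cis to C15)
Conditions: [(Ph3P)CuH]6 (0.2 equiv, 1.2 equiv of hydride), toluene, −40 → 0 °C; aq. NH4Cl
Reagents that add atoms: none
Why: Reductive aldol cyclization: conjugate reduction by copper hydride forms the copper enolate only at C4, which adds to the ring ketone (5-enolexo closure of ring A) through a closed chelated six-membered transition state, so that the tether from C1 enforces the cis ring fusion (5-OH cis to C15) and chelation places the acetyl group cis to the new hydroxyl.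

Step 7
Reactants: 11 1-[(3S,3aS,8aR)-3a-hydroxy-6,8a-dimethyl-1,2,3,3a,4,5,8,8a-octahydroazulen-3-yl]ethan-1-one
Product: 13 (1R,4S,5S,8S,9S)-5,8-epoxy-9-hydroxy-12-nordaucan-11-one (5β,8β-oxygen bridge, 9α-OH, 4β-acetyl), via 8α,9α-epoxide 12 (not isolated)
Conditions: mCPBA (1.1 equiv), CH2Cl2, 0 °C → rt (cat. CSA to complete the cyclization)
Reagents that add atoms: 3-chloroperoxybenzoic acid (mCPBA), O=C(OO)c1cccc(Cl)c1
Why: Peracid epoxidation of the trisubstituted C8=C9 alkene on the α-face, away from C15 and the 5-OH, is followed by transannular opening of the epoxide by the 5-OH at the tertiary C8 with inversion (the behaviour of the parent alcohol carotol toward peracids), so the configurations of C8 and C9 follow from the mechanism because only the α-epoxide can cyclize.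

Step 8
Reactants: 13 (1R,4S,5S,8S,9S)-5,8-epoxy-9-hydroxy-12-nordaucan-11-one
Product: 14 (1R,4S,5S,8S,9S)-5,8-epoxy-9-hydroxy-12-nordauc-11(13)-en-11-yl trifluoromethanesulfonate
Conditions: LiN(iPr)2 (2.2 equiv), THF, −78 °C; N-(5-chloropyridin-2-yl)triflimide (1.1 equiv), −78 °C; aq. NH4Cl
Reagents that add atoms: N-(5-chloropyridin-2-yl)-1,1,1-trifluoro-N-[(trifluoromethyl)sulfonyl]methanesulfonamide, O=S(=O)(N(c1ccc(Cl)cn1)S(=O)(=O)C(F)(F)F)C(F)(F)F
Why: Kinetic deprotonation of the methyl ketone at C13 (after the 9-OH) and O-sulfonylation of the enolate should give the terminal enol triflate, and the low temperature prevents enolization toward C4, which would expel the β-alkoxy bridge.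

Step 9
Reactants: 15 4-hydroxy-3-methoxybenzoic acid; 16 tributyl(iodomethyl)stannane
Product: 17 (tributylstannyl)methyl 4-hydroxy-3-methoxybenzoate
Conditions: KHCO3 (1.05 equiv), DMF, rt
Reagents that add atoms: none
Why: SN2 O-alkylation of the carboxylate, the only group that hydrogencarbonate deprotonates, with the activated α-stannyl iodide should leave the phenol free.

Step 10
Reactants: 14 (1R,4S,5S,8S,9S)-5,8-epoxy-9-hydroxy-12-nordauc-11(13)-en-11-yl trifluoromethanesulfonate; 17 (tributylstannyl)methyl 4-hydroxy-3-methoxybenzoate
Product: 18 (1R,4R,5S,8S,9S)-5,8-epoxy-9-hydroxydauc-11(13)-en-12-yl 4-hydroxy-3-methoxybenzoate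
Conditions: Pd2(dba)3 (5 mol%), AsPh3 (20 mol%), CuI (20 mol%), LiCl (3 equiv), NMP, 50 °C
Reagents that add atoms: none
Why: Migita–Kosugi–Stille coupling: zerovalent palladium inserts into the C11–O bond of the alkenyl triflate, the (aroyloxy)methyl group passes from tin through copper to palladium, and reductive elimination forms the C11–C12 sp2–sp3 bond between two carbons that are both acceptors by nature (a ketone carbon and a formaldehyde-level O–CH2), the latter used with reversed polarity. The closest known reactions are the palladium-catalysed hydroxymethylation and alkoxymethylation of aryl and alkenyl halides or triflates with Bu3SnCH2OR and the palladium/copper couplings of α-acyloxyalkyl stannanes. No ring is closed and no stereocenter is formed; the five ring stereocenters are not touched and C11 becomes stereogenic only in step 11. The step needs transfer of the oxygen-bearing methyl group in preference to butyl, which the α-oxygen and the coordination of the ester carbonyl to tin should secure, and it needs the product allylic ester to survive, for which the weakly donating AsPh3 ligand, the moderate temperature and the absence of base are chosen. The free 9-OH and the free phenol are compatible with the neutral conditions, so the complete ester side chain is attached without protecting groups.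

Step 11
Reactants: 18 (1R,4R,5S,8S,9S)-5,8-epoxy-9-hydroxydauc-11(13)-en-12-yl 4-hydroxy-3-methoxybenzoate
Product: 19 (1R,4R,5S,8S,9S,11S)-5,8-epoxy-9-hydroxydaucan-12-yl 4-hydroxy-3-methoxybenzoate (target CNP0277205.1)
Conditions: H2 (1 atm), RhCl(PPh3)3 (10 mol%), benzene–EtOH, rt
Reagents that add atoms: none
Why: Homogeneous hydrogenation of the 1,1-disubstituted C11=C13 alkene under substrate control: in the conformer that minimises A(1,2) strain the C4–H lies next to the C12 methylene and the bridgehead C5 stands perpendicular to the alkene plane, so hydrogen should be delivered to the open face anti to C5, which corresponds to 11S.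

Compound list
1 | 4-methylpent-4-enoic acid | C=C(C)CCC(=O)O | starting material
2 | prop-2-en-1-yl propanoate (allyl propionate) | CCC(=O)OCC=C | starting material
3 | 1-(4-methylpent-4-enoyl)imidazole | C=C(C)CCC(=O)n1ccnc1 | intermediate (not isolated)
4 | prop-2-en-1-yl 2,6-dimethyl-3-oxohept-6-enoate (racemic) | C=CCOC(=O)C(C)C(=O)CCC(C)=C | intermediate
5 | 3-bromoprop-1-ene (allyl bromide) | C=CCBr | starting material
6 | prop-2-en-1-yl 2,6-dimethyl-3-oxo-2-(prop-2-en-1-yl)hept-6-enoate (racemic) | C=CCOC(=O)C(C)(CC=C)C(=O)CCC(C)=C | intermediate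
7 | prop-2-en-1-yl 1,4-dimethyl-7-oxocyclohept-3-ene-1-carboxylate (racemic) | C=CCOC(=O)C1(C)CC=C(C)CCC1=O | intermediate
8 | (2R)-2,5-dimethyl-2-(prop-2-en-1-yl)cyclohept-4-en-1-one | C=CC[C@]1(C)CC=C(C)CCC1=O | intermediate
9 | but-3-en-2-one (methyl vinyl ketone) | CC(=O)C=C | starting material
10 | (2R)-2,5-dimethyl-2-[(2E)-4-oxopent-2-en-1-yl]cyclohept-4-en-1-one | CC(=O)/C=C/C[C@]1(C)CC=C(C)CCC1=O | intermediate
11 | 1-[(3S,3aS,8aR)-3a-hydroxy-6,8a-dimethyl-1,2,3,3a,4,5,8,8a-octahydroazulen-3-yl]ethan-1-one | CC(=O)[C@H]1CC[C@]2(C)CC=C(C)CC[C@]12O | intermediate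
12 | (1R,4S,5S)-8α,9α-epoxy-5-hydroxy-12-nordaucan-11-one (epoxide anti to the 5-OH) | CC(=O)[C@H]1CC[C@]2(C)C[C@@H]3O[C@]3(C)CC[C@]12O | intermediate (not isolated)
13 | (1R,4S,5S,8S,9S)-5,8-epoxy-9-hydroxy-12-nordaucan-11-one | CC(=O)[C@H]1CC[C@]2(C)C[C@H](O)[C@]3(C)CC[C@]12O3 | intermediate
14 | (1R,4S,5S,8S,9S)-5,8-epoxy-9-hydroxy-12-nordauc-11(13)-en-11-yl trifluoromethanesulfonate | C=C(OS(=O)(=O)C(F)(F)F)[C@H]1CC[C@]2(C)C[C@H](O)[C@]3(C)CC[C@]12O3 | intermediate
15 | 4-hydroxy-3-methoxybenzoic acid (vanillic acid) | COc1cc(C(=O)O)ccc1O | starting material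
16 | tributyl(iodomethyl)stannane | CCCC[Sn](CCCC)(CCCC)CI | starting material
17 | (tributylstannyl)methyl 4-hydroxy-3-methoxybenzoate | CCCC[Sn](CCCC)(CCCC)COC(=O)c1ccc(O)c(OC)c1 | intermediate
18 | (1R,4R,5S,8S,9S)-5,8-epoxy-9-hydroxydauc-11(13)-en-12-yl 4-hydroxy-3-methoxybenzoate | COc1cc(C(=O)OCC(=C)[C@H]2CC[C@]3(C)C[C@H](O)[C@]4(C)CC[C@]23O4)ccc1O | intermediate
19 | (1R,4R,5S,8S,9S,11S)-5,8-epoxy-9-hydroxydaucan-12-yl 4-hydroxy-3-methoxybenzoate | COc1cc(C(=O)OC[C@@H](C)[C@H]2CC[C@]3(C)C[C@H](O)[C@]4(C)CC[C@]23O4)ccc1O | target

Total step count: 11. Longest linear sequence: 10 steps (steps 1 to 8, 10 and 11; step 9 prepares the stannane).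

Steps most likely to fail

Step 10. Transfer of the sp3 (aroyloxy)methyl group from tin may be slower than protodestannylation or butyl transfer, and zerovalent palladium may ionize the allylic ester of the product. The fallback sets out from 14 and carries the C12 unit as a hydroxymethyl group: Stille coupling of 14 with (tributylstannyl)methanol (Pd(PPh3)4, LiCl, dioxane, 100 °C) should give (1R,4R,5S,8S,9S)-5,8-epoxydauc-11(13)-ene-9,12-diol F1, whose allylic alcohol is not ionized by palladium. Mitsunobu esterification of the primary allylic hydroxyl of F1 with vanillic acid 15 (PPh3, DIAD, THF, 0 °C) then comes back to the route at 18. The carboxylic acid should react in preference to the phenol, and the hindered 9-OH should not react.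

Step 11. Facial selectivity of hydrogen delivery to the C11=C13 alkene may be low or reversed, because it rests on a conformational preference of an exocyclic group.

Step 7. The peracid may attack the β-face of the ring alkene, syn to the hydroxyl, giving an epoxide that cannot be opened transannularly. The fallback inverts the facial outcome through a halohydrin and sets out from 11. With N-bromosuccinimide in aqueous DME at 0 °C, a β-bromonium ion is opened by water at the tertiary C8 from the α-face to give (1R,4S,5S)-9β-bromo-5,8α-dihydroxy-12-nordaucan-11-one F2. K2CO3 in MeOH at 0 °C closes F2 with inversion at C9 to the α-epoxide 12, which cyclizes with catalytic CSA and comes back to the route at 13.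

Further compounds
F1 | step 10 | (1R,4R,5S,8S,9S)-5,8-epoxydauc-11(13)-ene-9,12-diol | OCC(=C)[C@H]1CC[C@]2(C)C[C@H](O)[C@]3(C)CC[C@]12O3
F2 | step 7 | (1R,4S,5S)-9β-bromo-5,8α-dihydroxy-12-nordaucan-11-one | CC(=O)[C@H]1CC[C@]2(C)C[C@@H](Br)[C@](C)(O)CC[C@]12O
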